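**Strategy.** Everything rests on unzipping the trans-decalin across C5–C10 and C8–C9 (labdane numbering): ring B is a Diels–Alder cyclohexene and ring A is the C1–C4 tether. One chelate-controlled intramolecular [4+2] cycloaddition of an E β-methyl enoyl oxazolidinone (C9=C10) onto an E,E-diene (C5–C8) closes rings A and B and sets C5, C8, C9 and quaternary C10 together, exploiting the quaternary C10/tertiary C9 pair at the ring fusion. The precursor is acyclic trienimide 13 with the C4 gem-dimethyl tether and a C17 silyloxymethyl diene terminus, here as the bulkier tert-butyldiphenylsilyl ether for Lewis-acid tolerance; both E-trisubstituted alkenes of the route derive stereospecifically from one enol triflate.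

Key step: step 8

Remark: labdane numbering (C1–C20) is used for positions; β is the face of the C10 methyl group. Assumption: compounds 1, 2, 6 and 11 are purchased.

**Route**

Step 1
Reactants: 1 2,2-dimethylpent-4-enal; 2 triethyl 4-phosphonocrotonate
Product: 3 ethyl (2E,4E)-6,6-dimethylnona-2,4,8-trienoate
Conditions: LiN(SiMe3)2, THF, −78 °C to rt
Reagents that add atoms: none
Why: Vinylogous Horner–Wadsworth–Emmons olefination of a non-enolisable α-quaternary aldehyde with the stabilised phosphonate anion should give the E,E-dienoate (new C5=C6 alkene E under thermodynamic control).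

Step 2
Reactants: 3 ethyl (2E,4E)-6,6-dimethylnona-2,4,8-trienoate
Product: 4 (2E,4E)-6,6-dimethylnona-2,4,8-trien-1-ol
Conditions: i-Bu2AlH (2.2 equiv), CH2Cl2, −78 °C
Reagents that add atoms: none
Why: 1,2-Reduction of the conjugated ester to the allylic alcohol with i-Bu2AlH leaves the diene and the terminal alkene untouched.

Step 3
Reactants: 4 (2E,4E)-6,6-dimethylnona-2,4,8-trien-1-ol
Product: 5 tert-butyl{[(2E,4E)-6,6-dimethylnona-2,4,8-trien-1-yl]oxy}diphenylsilane
Conditions: TBDPSCl, imidazole, CH2Cl2, rt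
Reagents that add atoms: tert-butyl(chloro)diphenylsilane, CC(C)(C)[Si](Cl)(c1ccccc1)c1ccccc1
Why: Imidazole-mediated silylation of the primary alcohol; the bulky, weakly Lewis-basic silyl ether is chosen to survive borane, hydride, base and Me2AlCl.

Step 4
Reactants: 6 methyl acetoacetate
Product: 7 methyl (2E)-3-{[(trifluoromethyl)sulfonyl]oxy}but-2-enoate (triflate trans to the ester)
Conditions: Tf2O, aq. Me4NOH, toluene, 5 °C to rt
Reagents that add atoms: trifluoromethanesulfonic anhydride, O=S(=O)(OS(=O)(=O)C(F)(F)F)C(F)(F)F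
Why: Biphasic O-triflation of the β-keto ester enolate, in which the non-chelating tetramethylammonium counter-ion favours the enolate with its oxygen anti to the ester and hence the E enol triflate (geometry to be confirmed by NOE).

Step 5
Reactants: 5 tert-butyl{[(2E,4E)-6,6-dimethylnona-2,4,8-trien-1-yl]oxy}diphenylsilane; 7 methyl (2E)-3-{[(trifluoromethyl)sulfonyl]oxy}but-2-enoate
Product: 9 methyl (2E,8E,10E)-12-{[tert-butyl(diphenyl)silyl]oxy}-3,7,7-trimethyldodeca-2,8,10-trienoate, via alkyl-9-BBN borane 8 (not isolated)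
Conditions: 9-BBN-H, THF, 0 °C to rt; then 7, PdCl2(dppf) (5 mol %), aq. K3PO4, THF/DMF, rt
Reagents that add atoms: 9-borabicyclo[3.3.1]nonane, [H]B1C2CCCC1CCC2 (boron unit present only in 8; it adds only hydrogen to 9)
Why: Anti-Markovnikov hydroboration of the monosubstituted alkene (much faster than attack on the internal conjugated diene) followed by B-alkyl Suzuki–Miyaura coupling, which proceeds with retention at the enol triflate and so places the chain trans to the ester (2E, methyl cis to the carbonyl).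

Step 6
Reactants: 9 methyl (2E,8E,10E)-12-{[tert-butyl(diphenyl)silyl]oxy}-3,7,7-trimethyldodeca-2,8,10-trienoate
Product: 10 (2E,8E,10E)-12-{[tert-butyl(diphenyl)silyl]oxy}-3,7,7-trimethyldodeca-2,8,10-trienoic acid
Conditions: LiOH, THF/MeOH/H2O, rt to 40 °C; then 1 M HCl to pH 3
Reagents that add atoms: lithium hydroxide, [Li+].[OH-]
Why: Ester saponification; the silyl ether and the enoate geometry are stable to hydroxide at this temperature.

Step 7
Reactants: 10 (2E,8E,10E)-12-{[tert-butyl(diphenyl)silyl]oxy}-3,7,7-trimethyldodeca-2,8,10-trienoic acid; 11 (S)-4-benzyl-2-oxazolidinone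
Product: 13 (4S)-4-benzyl-3-[(2E,8E,10E)-12-{[tert-butyl(diphenyl)silyl]oxy}-3,7,7-trimethyldodeca-2,8,10-trienoyl]-1,3-oxazolidin-2-one, via mixed pivalic anhydride 12 (not isolated)
Conditions: PivCl, Et3N, THF, −20 °C; then 11, LiCl, 0 °C to rt
Reagents that add atoms: pivaloyl chloride, CC(C)(C)C(Cl)=O (pivaloyl unit present only in 12)
Why: N-Acylation of the oxazolidinone by the mixed anhydride at its less hindered enoyl carbonyl with LiCl activation; no stereocentre is formed and the auxiliary centre is untouched.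

Step 8
Reactants: 13 (4S)-4-benzyl-3-[(2E,8E,10E)-12-{[tert-butyl(diphenyl)silyl]oxy}-3,7,7-trimethyldodeca-2,8,10-trienoyl]-1,3-oxazolidin-2-one
Product: 14 (4S)-4-benzyl-3-{[(1S,2S,4aS,8aS)-2-({[tert-butyl(diphenyl)silyl]oxy}methyl)-5,5,8a-trimethyl-1,2,4a,5,6,7,8,8a-octahydronaphthalen-1-yl]carbonyl}-1,3-oxazolidin-2-one (9β-acyl, 8β-CH2OSi, 10β-methyl, 5α-H, C6=C7 alkene)
Conditions: Me2AlCl (1.5 equiv), CH2Cl2, −30 to 0 °C; then 1 M HCl
Reagents that add atoms: none
Why: Me2AlCl in excess converts the imide into a cationic two-point aluminium chelate that locks the enoyl unit s-cis and lowers its LUMO, and the tethered diene then adds in a concerted but asynchronous intramolecular [4+2] cycloaddition (C5–C10 bonding ahead of C8–C9), the known Lewis-acid-promoted intramolecular Diels–Alder reaction of 2,8,10-trienoyl oxazolidinones to trans-fused octalins. Ring B is closed by the cycloaddition proper (new bonds C5–C10 and C8–C9 across the C5–C8 diene), and ring A is closed in the same event because the C1–C4 tether, folded chair-like, links C10 to C5 (six-membered, tether exo). C9 is controlled by the benzyl group of the auxiliary, which covers the Re face of C9 in the chelate so that C8 bonds to the Si face; C10 follows from the E dienophile geometry (suprafacial addition keeps C11 cis to the C10 methyl); C5 follows from the carbonyl-endo, tether-exo geometry (H5 trans to the C10 methyl, hence trans fusion); C8 follows from the E,E-diene in the same endo geometry (CH2OSi cis to C11) and is erased later. The step needs endo over exo selectivity and a single dienophile face: chelation enforces both, A(1,3) strain between the C10 methyl and the imide nitrogen excludes the s-trans rotamer, the C4 gem-dimethyl group pre-folds the tether and offsets the lower reactivity of the β-methyl dienophile, and the bulky silyl ether keeps the dienylic oxygen away from the Lewis acid.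

Step 9
Reactants: 14 the cycloadduct imide
Product: 15 [(1S,2S,4aS,8aS)-2-({[tert-butyl(diphenyl)silyl]oxy}methyl)-5,5,8a-trimethyl-1,2,4a,5,6,7,8,8a-octahydronaphthalen-1-yl]methanol
Conditions: LiBH4, MeOH (1 equiv), THF, 0 °C
Reagents that add atoms: none
Why: Reductive cleavage of the N-acyl oxazolidinone by hydride attack at the lithium-chelated exocyclic carbonyl gives the C11 alcohol and releases the auxiliary for recovery without touching C9.

Step 10
Reactants: 15 the C11 alcohol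
Product: 16 (1S,2S,4aS,8aS)-2-({[tert-butyl(diphenyl)silyl]oxy}methyl)-5,5,8a-trimethyl-1,2,4a,5,6,7,8,8a-octahydronaphthalene-1-carbaldehyde
Conditions: Dess–Martin periodinane, pyridine, CH2Cl2, 0 °C to rt
Reagents that add atoms: none
Why: Dess–Martin oxidation of the primary alcohol under buffered, non-basic conditions should give the aldehyde without epimerising C9.

Step 11
Reactants: 16 the C11 aldehyde
Product: 17 tert-butyl{[(1S,2S,4aS,8aR)-1-ethenyl-5,5,8a-trimethyl-1,2,4a,5,6,7,8,8a-octahydronaphthalen-2-yl]methoxy}diphenylsilane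
Conditions: Ph3PCH3Br, KN(SiMe3)2, THF, 0 °C; then 16, −78 °C to rt
Reagents that add atoms: methylenetriphenylphosphorane, C=P(c1ccccc1)(c1ccccc1)c1ccccc1, made in the flask from methyltriphenylphosphonium bromide, C[P+](c1ccccc1)(c1ccccc1)c1ccccc1.[Br-]
Why: Wittig methylenation with the unstabilised ylide is fast even on hindered aldehydes, and cold addition to the preformed ylide minimises enolisation at C9.

Step 12
Reactants: 17 the C9 vinyl compound; 7 methyl (2E)-3-{[(trifluoromethyl)sulfonyl]oxy}but-2-enoate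
Product: 19 methyl (2E)-5-[(1S,2S,4aS,8aR)-2-({[tert-butyl(diphenyl)silyl]oxy}methyl)-5,5,8a-trimethyl-1,2,4a,5,6,7,8,8a-octahydronaphthalen-1-yl]-3-methylpent-2-enoate, via alkyl-9-BBN borane 18 (not isolated)
Conditions: 9-BBN-H, THF, rt to 50 °C; then 7, PdCl2(dppf) (5 mol %), aq. K3PO4, THF/DMF, rt
Reagents that add atoms: 9-borabicyclo[3.3.1]nonane, [H]B1C2CCCC1CCC2 (boron unit present only in 18; it adds only hydrogen to 19)
Why: Hydroboration of the monosubstituted C11=C12 alkene with boron at C12 (the hindered ring alkene C6=C7 is spared) and B-alkyl Suzuki–Miyaura coupling with retention at the same E enol triflate sets the 13E alkene.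

Step 13
Reactants: 19 the side-chain enoate
Product: 20 (2E)-5-[(1S,2S,4aS,8aR)-2-({[tert-butyl(diphenyl)silyl]oxy}methyl)-5,5,8a-trimethyl-1,2,4a,5,6,7,8,8a-octahydronaphthalen-1-yl]-3-methylpent-2-en-1-ol
Conditions: i-Bu2AlH (2.2 equiv), CH2Cl2, −78 °C
Reagents that add atoms: none
Why: 1,2-Reduction of the enoate to the allylic alcohol with i-Bu2AlH preserves alkene geometry and the silyl ether.

Step 14
Reactants: 20 the C15 allylic alcohol
Product: 21 (2E)-5-[(1S,2S,4aS,8aR)-2-({[tert-butyl(diphenyl)silyl]oxy}methyl)-5,5,8a-trimethyl-1,2,4a,5,6,7,8,8a-octahydronaphthalen-1-yl]-3-methylpent-2-en-1-yl acetate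
Conditions: Ac2O, pyridine, DMAP (cat.), CH2Cl2, 0 °C to rt
Reagents that add atoms: acetic anhydride, CC(=O)OC(C)=O
Why: DMAP-catalysed acetylation of the only free (primary allylic) hydroxyl group.

Step 15
Reactants: 21 the silyl ether acetate
Product: 22 (2E)-5-[(1S,2S,4aS,8aR)-2-(hydroxymethyl)-5,5,8a-trimethyl-1,2,4a,5,6,7,8,8a-octahydronaphthalen-1-yl]-3-methylpent-2-en-1-yl acetate
Conditions: Bu4NF, AcOH (1:1), THF, rt
Reagents that add atoms: none
Why: Fluoride-driven desilylation (Si–F bond formation), buffered with acetic acid so that the allylic acetate is not cleaved.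

Step 16
Reactants: 22 the C17 alcohol
Product: 24 (2E)-5-[(1R,4aS,8aS)-2-formyl-5,5,8a-trimethyl-1,4,4a,5,6,7,8,8a-octahydronaphthalen-1-yl]-3-methylpent-2-en-1-yl acetate, via β,γ-unsaturated aldehyde 23 (not isolated)
Conditions: (COCl)2, DMSO, CH2Cl2, −78 °C; Et3N, −78 to 0 °C; then DBU, rt
Reagents that add atoms: none
Why: Swern oxidation gives the β,γ-unsaturated aldehyde and DBU then moves the C6=C7 double bond into conjugation through the dienolate (deprotonation at C8, reprotonation at C6), which erases C8 and cannot touch C9 because its hydrogen is not vinylogously acidic.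

Step 17
Reactants: 24 the C17 enal
Product: 25 (1R,4aS,8aS)-1-[(3E)-5-(acetyloxy)-3-methylpent-3-en-1-yl]-5,5,8a-trimethyl-1,4,4a,5,6,7,8,8a-octahydronaphthalene-2-carboxylic acid (target; 5S,9R,10S in labdane numbering)
Conditions: NaClO2, NaH2PO4, 2-methyl-2-butene, t-BuOH/H2O, rt
Reagents that add atoms: sodium chlorite, [Na+].[O-]Cl=O
Why: Pinnick oxidation converts the enal to the acid at mildly acidic pH, leaving the acetate and the alkenes intact while 2-methyl-2-butene scavenges HOCl.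

**Compound list**

1 | 2,2-dimethylpent-4-enal | C=CCC(C)(C)C=O | starting material
2 | triethyl 4-phosphonocrotonate | CCOC(=O)/C=C/CP(=O)(OCC)OCC | starting material
3 | ethyl (2E,4E)-6,6-dimethylnona-2,4,8-trienoate | CCOC(=O)/C=C/C=C/C(C)(C)CC=C | intermediate
4 | (2E,4E)-6,6-dimethylnona-2,4,8-trien-1-ol | OC/C=C/C=C/C(C)(C)CC=C | intermediate
5 | tert-butyl{[(2E,4E)-6,6-dimethylnona-2,4,8-trien-1-yl]oxy}diphenylsilane | C=CCC(C)(C)/C=C/C=C/CO[Si](c1ccccc1)(c2ccccc2)C(C)(C)C | intermediate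
6 | methyl acetoacetate | COC(=O)CC(C)=O | starting material
7 | methyl (2E)-3-{[(trifluoromethyl)sulfonyl]oxy}but-2-enoate | COC(=O)/C=C(\C)OS(=O)(=O)C(F)(F)F | intermediate
8 | 9-[(5E,7E)-9-{[tert-butyl(diphenyl)silyl]oxy}-4,4-dimethylnona-5,7-dien-1-yl]-9-borabicyclo[3.3.1]nonane | CC(C)(C)[Si](OC/C=C/C=C/C(C)(C)CCCB1C2CCCC1CCC2)(c3ccccc3)c4ccccc4 | intermediate (not isolated)
9 | methyl (2E,8E,10E)-12-{[tert-butyl(diphenyl)silyl]oxy}-3,7,7-trimethyldodeca-2,8,10-trienoate | COC(=O)/C=C(\C)CCCC(C)(C)/C=C/C=C/CO[Si](c1ccccc1)(c2ccccc2)C(C)(C)C | intermediate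
10 | (2E,8E,10E)-12-{[tert-butyl(diphenyl)silyl]oxy}-3,7,7-trimethyldodeca-2,8,10-trienoic acid | OC(=O)/C=C(\C)CCCC(C)(C)/C=C/C=C/CO[Si](c1ccccc1)(c2ccccc2)C(C)(C)C | intermediate
11 | (S)-4-benzyl-2-oxazolidinone | O=C1N[C@@H](Cc2ccccc2)CO1 | starting material
12 | mixed anhydride of 10 with pivalic acid | CC(C)(C)C(=O)OC(=O)/C=C(\C)CCCC(C)(C)/C=C/C=C/CO[Si](c1ccccc1)(c2ccccc2)C(C)(C)C | intermediate (not isolated)
13 | (4S)-4-benzyl-3-[(2E,8E,10E)-12-{[tert-butyl(diphenyl)silyl]oxy}-3,7,7-trimethyldodeca-2,8,10-trienoyl]-1,3-oxazolidin-2-one | O=C1OC[C@H](Cc2ccccc2)N1C(=O)/C=C(\C)CCCC(C)(C)/C=C/C=C/CO[Si](c3ccccc3)(c4ccccc4)C(C)(C)C | intermediate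
14 | (4S)-4-benzyl-3-{[(1S,2S,4aS,8aS)-2-({[tert-butyl(diphenyl)silyl]oxy}methyl)-5,5,8a-trimethyl-1,2,4a,5,6,7,8,8a-octahydronaphthalen-1-yl]carbonyl}-1,3-oxazolidin-2-one | O=C1OC[C@H](Cc2ccccc2)N1C(=O)[C@H]3[C@@H](CO[Si](c5ccccc5)(c6ccccc6)C(C)(C)C)C=C[C@H]4C(C)(C)CCC[C@]34C | intermediate
15 | [(1S,2S,4aS,8aS)-2-({[tert-butyl(diphenyl)silyl]oxy}methyl)-5,5,8a-trimethyl-1,2,4a,5,6,7,8,8a-octahydronaphthalen-1-yl]methanol | OC[C@H]1[C@@H](CO[Si](c3ccccc3)(c4ccccc4)C(C)(C)C)C=C[C@H]2C(C)(C)CCC[C@]12C | intermediate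
16 | (1S,2S,4aS,8aS)-2-({[tert-butyl(diphenyl)silyl]oxy}methyl)-5,5,8a-trimethyl-1,2,4a,5,6,7,8,8a-octahydronaphthalene-1-carbaldehyde | O=C[C@H]1[C@@H](CO[Si](c3ccccc3)(c4ccccc4)C(C)(C)C)C=C[C@H]2C(C)(C)CCC[C@]12C | intermediate
17 | tert-butyl{[(1S,2S,4aS,8aR)-1-ethenyl-5,5,8a-trimethyl-1,2,4a,5,6,7,8,8a-octahydronaphthalen-2-yl]methoxy}diphenylsilane | C=C[C@H]1[C@@H](CO[Si](c3ccccc3)(c4ccccc4)C(C)(C)C)C=C[C@H]2C(C)(C)CCC[C@]12C | intermediate
18 | 9-{2-[(1S,2S,4aS,8aR)-2-({[tert-butyl(diphenyl)silyl]oxy}methyl)-5,5,8a-trimethyl-1,2,4a,5,6,7,8,8a-octahydronaphthalen-1-yl]ethyl}-9-borabicyclo[3.3.1]nonane | C1CCC2CCCC1B2CC[C@H]3[C@@H](CO[Si](c5ccccc5)(c6ccccc6)C(C)(C)C)C=C[C@H]4C(C)(C)CCC[C@]34C | intermediate (not isolated)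
19 | methyl (2E)-5-[(1S,2S,4aS,8aR)-2-({[tert-butyl(diphenyl)silyl]oxy}methyl)-5,5,8a-trimethyl-1,2,4a,5,6,7,8,8a-octahydronaphthalen-1-yl]-3-methylpent-2-enoate | COC(=O)/C=C(\C)CC[C@H]1[C@@H](CO[Si](c3ccccc3)(c4ccccc4)C(C)(C)C)C=C[C@H]2C(C)(C)CCC[C@]12C | intermediate
20 | (2E)-5-[(1S,2S,4aS,8aR)-2-({[tert-butyl(diphenyl)silyl]oxy}methyl)-5,5,8a-trimethyl-1,2,4a,5,6,7,8,8a-octahydronaphthalen-1-yl]-3-methylpent-2-en-1-ol | OC/C=C(\C)CC[C@H]1[C@@H](CO[Si](c3ccccc3)(c4ccccc4)C(C)(C)C)C=C[C@H]2C(C)(C)CCC[C@]12C | intermediate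
21 | (2E)-5-[(1S,2S,4aS,8aR)-2-({[tert-butyl(diphenyl)silyl]oxy}methyl)-5,5,8a-trimethyl-1,2,4a,5,6,7,8,8a-octahydronaphthalen-1-yl]-3-methylpent-2-en-1-yl acetate | CC(=O)OC/C=C(\C)CC[C@H]1[C@@H](CO[Si](c3ccccc3)(c4ccccc4)C(C)(C)C)C=C[C@H]2C(C)(C)CCC[C@]12C | intermediate
22 | (2E)-5-[(1S,2S,4aS,8aR)-2-(hydroxymethyl)-5,5,8a-trimethyl-1,2,4a,5,6,7,8,8a-octahydronaphthalen-1-yl]-3-methylpent-2-en-1-yl acetate | CC(=O)OC/C=C(\C)CC[C@H]1[C@@H](CO)C=C[C@H]2C(C)(C)CCC[C@]12C | intermediate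
23 | (2E)-5-[(1S,2S,4aS,8aR)-2-formyl-5,5,8a-trimethyl-1,2,4a,5,6,7,8,8a-octahydronaphthalen-1-yl]-3-methylpent-2-en-1-yl acetate | CC(=O)OC/C=C(\C)CC[C@H]1[C@@H](C=O)C=C[C@H]2C(C)(C)CCC[C@]12C | intermediate (not isolated)
24 | (2E)-5-[(1R,4aS,8aS)-2-formyl-5,5,8a-trimethyl-1,4,4a,5,6,7,8,8a-octahydronaphthalen-1-yl]-3-methylpent-2-en-1-yl acetate | CC(=O)OC/C=C(\C)CC[C@H]1C(C=O)=CC[C@H]2C(C)(C)CCC[C@]12C | intermediate
25 | (1R,4aS,8aS)-1-[(3E)-5-(acetyloxy)-3-methylpent-3-en-1-yl]-5,5,8a-trimethyl-1,4,4a,5,6,7,8,8a-octahydronaphthalene-2-carboxylic acid | CC(=O)OC/C=C(\C)CC[C@H]1C(C(=O)O)=CC[C@H]2C(C)(C)CCC[C@]12C | target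

**Step count and risks**

Total step count: 17. Longest linear sequence: 16 steps (steps 1–3 and 5–17; step 4 is the one-step side branch that supplies 7 for steps 5 and 12).

Steps most likely to fail, riskiest first:

1. Step 8. The β-methyl dienophile may cyclise too slowly under stoichiometric Me2AlCl. Ionisation of the dienylic silyl ether by the Lewis acid, or loss of endo and facial control at the higher temperature then needed, could take over. The fallback sets out from acid 10 and returns at alcohol 15; it moves the source of asymmetry from the auxiliary to a catalyst and uses a stronger, substoichiometric activator. Acid 10 is acylated onto achiral oxazolidin-2-one through the same mixed anhydride 12 (LiCl, Et3N, THF) to give 3-[(2E,8E,10E)-12-{[tert-butyl(diphenyl)silyl]oxy}-3,7,7-trimethyldodeca-2,8,10-trienoyl]-1,3-oxazolidin-2-one F1. A catalytic enantioselective intramolecular Diels–Alder reaction with the dicationic divalent copper bis(oxazoline) complex [Cu((R,R)-t-Bu-box)](SbF6)2 (5–10 mol %, CH2Cl2, rt) should then give the cycloadduct 3-{[(1S,2S,4aS,8aS)-2-({[tert-butyl(diphenyl)silyl]oxy}methyl)-5,5,8a-trimethyl-1,2,4a,5,6,7,8,8a-octahydronaphthalen-1-yl]carbonyl}-1,3-oxazolidin-2-one F2. This catalyst class is known to cyclise trienoyl oxazolidinones with endo selectivity, and on the square-planar chelate model the (R,R) ligand exposes the C9 Si face, the face used in step 8. LiBH4 reduction of F2 (as in step 9) gives 15.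

2. Step 9. The C11 carbonyl is flanked by quaternary C10 and substituted C8, so hydride may attack the ring carbonyl of the oxazolidinone and open the auxiliary instead of releasing the alcohol. The fallback sets out from 14 and returns at 17; it unloads the auxiliary intramolecularly. Bu4NF in THF removes the silyl group to give the hydroxy imide (4S)-4-benzyl-3-{[(1S,2S,4aS,8aS)-2-(hydroxymethyl)-5,5,8a-trimethyl-1,2,4a,5,6,7,8,8a-octahydronaphthalen-1-yl]carbonyl}-1,3-oxazolidin-2-one F3, which is not isolated. Its C17 alkoxide, cis to the acyl group, attacks C11 (5-exo-trig) to give the cis-fused γ-lactone (3aS,5aS,9aS,9bS)-6,6,9a-trimethyl-3a,5a,6,7,8,9,9a,9b-octahydronaphtho[1,2-c]furan-1(3H)-one F4 and free 11. Reduction with i-Bu2AlH at −78 °C gives the lactol (3aS,5aS,9aS,9bS)-6,6,9a-trimethyl-1,3,3a,5a,6,7,8,9,9a,9b-decahydronaphtho[1,2-c]furan-1-ol F5 (anomeric mixture). Wittig methylenation with excess Ph3P=CH2 opens the lactol to [(1S,2S,4aS,8aR)-1-ethenyl-5,5,8a-trimethyl-1,2,4a,5,6,7,8,8a-octahydronaphthalen-2-yl]methanol F6. Silylation (TBDPSCl, imidazole) gives 17.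

3. Step 12. Hydroboration of the hindered C9 vinyl group may be slow enough for the ring alkene to compete, or base hydrolysis of the enol triflate may outrun transmetalation. The fallback sets out from aldehyde 16 and returns at 19; it builds the side chain by carbonyl olefination and bypasses steps 11 and 12. Wittig reaction of 16 with 1-(triphenylphosphoranylidene)propan-2-one (toluene, 80 °C) gives the enone (3E)-4-[(1S,2S,4aS,8aR)-2-({[tert-butyl(diphenyl)silyl]oxy}methyl)-5,5,8a-trimethyl-1,2,4a,5,6,7,8,8a-octahydronaphthalen-1-yl]but-3-en-2-one F7. Chemoselective 1,4-reduction with [(Ph3P)CuH]6 gives the methyl ketone 4-[(1S,2S,4aS,8aR)-2-({[tert-butyl(diphenyl)silyl]oxy}methyl)-5,5,8a-trimethyl-1,2,4a,5,6,7,8,8a-octahydronaphthalen-1-yl]butan-2-one F8. Horner–Wadsworth–Emmons olefination with trimethyl phosphonoacetate and NaH in THF gives 19; the expected minor 13Z isomer would be removed by chromatography at 19 or 20.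

Further compounds

F1 | step 8 | 3-[(2E,8E,10E)-12-{[tert-butyl(diphenyl)silyl]oxy}-3,7,7-trimethyldodeca-2,8,10-trienoyl]-1,3-oxazolidin-2-one | O=C1OCCN1C(=O)/C=C(\C)CCCC(C)(C)/C=C/C=C/CO[Si](c2ccccc2)(c3ccccc3)C(C)(C)C
F2 | step 8 | 3-{[(1S,2S,4aS,8aS)-2-({[tert-butyl(diphenyl)silyl]oxy}methyl)-5,5,8a-trimethyl-1,2,4a,5,6,7,8,8a-octahydronaphthalen-1-yl]carbonyl}-1,3-oxazolidin-2-one | O=C1OCCN1C(=O)[C@H]2[C@@H](CO[Si](c4ccccc4)(c5ccccc5)C(C)(C)C)C=C[C@H]3C(C)(C)CCC[C@]23C
F3 | step 9 | (4S)-4-benzyl-3-{[(1S,2S,4aS,8aS)-2-(hydroxymethyl)-5,5,8a-trimethyl-1,2,4a,5,6,7,8,8a-octahydronaphthalen-1-yl]carbonyl}-1,3-oxazolidin-2-one | O=C1OC[C@H](Cc2ccccc2)N1C(=O)[C@H]3[C@@H](CO)C=C[C@H]4C(C)(C)CCC[C@]34C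
F4 | step 9 | (3aS,5aS,9aS,9bS)-6,6,9a-trimethyl-3a,5a,6,7,8,9,9a,9b-octahydronaphtho[1,2-c]furan-1(3H)-one | O=C1[C@H]3[C@@H](CO1)C=C[C@H]4C(C)(C)CCC[C@]34C
F5 | step 9 | (3aS,5aS,9aS,9bS)-6,6,9a-trimethyl-1,3,3a,5a,6,7,8,9,9a,9b-decahydronaphtho[1,2-c]furan-1-ol | OC1[C@H]3[C@@H](CO1)C=C[C@H]4C(C)(C)CCC[C@]34C
F6 | step 9 | [(1S,2S,4aS,8aR)-1-ethenyl-5,5,8a-trimethyl-1,2,4a,5,6,7,8,8a-octahydronaphthalen-2-yl]methanol | C=C[C@H]1[C@@H](CO)C=C[C@H]2C(C)(C)CCC[C@]12C
F7 | step 12 | (3E)-4-[(1S,2S,4aS,8aR)-2-({[tert-butyl(diphenyl)silyl]oxy}methyl)-5,5,8a-trimethyl-1,2,4a,5,6,7,8,8a-octahydronaphthalen-1-yl]but-3-en-2-one | CC(=O)/C=C/[C@H]1[C@@H](CO[Si](c3ccccc3)(c4ccccc4)C(C)(C)C)C=C[C@H]2C(C)(C)CCC[C@]12C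
F8 | step 12 | 4-[(1S,2S,4aS,8aR)-2-({[tert-butyl(diphenyl)silyl]oxy}methyl)-5,5,8a-trimethyl-1,2,4a,5,6,7,8,8a-octahydronaphthalen-1-yl]butan-2-one | CC(=O)CC[C@H]1[C@@H](CO[Si](c3ccccc3)(c4ccccc4)C(C)(C)C)C=C[C@H]2C(C)(C)CCC[C@]12C
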